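The route rests on the C3′–C4′ sp2–sp2 bond of the (2E,4E,6E)-5-methyldodecatrienoate on O3 of ring A. A Mizoroki–Heck reaction joins (1E,3E)-1-iodo-2-methylnona-1,3-diene to the C3 acrylate of the complete cis-eremophilane core. It forms this bond and the 2′E alkene in one operation and exploits the polarised C2′=C3′ acrylate double bond next to the ester carbonyl C1′, so the core needs no organometallic activation. The precursor is the acrylate ester of the 9-O-silylated 9,12-dihydroxy-8-oxo-7(11)Z-ene core, built from (S)-Wieland–Miescher ketone, with a ring-B-fused 3-methylfuran as latent (Z)-hydroxy enone.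

Key step: step 16

Remark: the decalin is numbered as in eremophilane (ring A = C1–C5, C10; ring B = C5–C10; C14 = 4-methyl, C15 = 5-methyl, C11–C13 = side chain on C7); β is the face of the C5 methyl, α the opposite face; primed locants belong to the acyl chain. (S)-Wieland–Miescher ketone, (E)-oct-2-enal, 1-(tert-butyldimethylsilyloxy)propan-2-one and acryloyl chloride are taken as commercial.

Step 1
Reactants: 1 (E)-oct-2-enal
Product: 2 (E)-non-3-en-1-yne
Conditions: TMSCHN2, LDA, THF, −78 °C → rt
Reagents that add atoms: (trimethylsilyl)diazomethane, C[Si](C)(C)C=[N+]=[N-]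
Why: Colvin rearrangement: lithiated TMS-diazomethane adds 1,2 to the aldehyde, Peterson-type loss of silanolate and of N2 gives an alkylidene carbene whose 1,2-H shift delivers the terminal alkyne; the E alkene is untouched and no stereocentre forms.

Step 2
Reactants: 2 (E)-non-3-en-1-yne
Product: 4 (1E,3E)-1-iodo-2-methylnona-1,3-diene, via dienyl(dimethyl)alane 3 (not isolated)
Conditions: AlMe3, Cp2ZrCl2 (25 mol %), CH2Cl2, 0 °C → rt; then I2, THF, −30 → 0 °C
Reagents that add atoms: trimethylaluminium, C[Al](C)C; iodine, II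
Why: Negishi zirconium-catalysed methylalumination adds Me and Al syn across the alkyne (Me to the internal carbon), and iodinolysis of the C–Al bond with retention fixes the 1E geometry (iodine trans to the C3=C4 vinyl group).

Step 3
Reactants: 5 (S)-Wieland–Miescher ketone
Product: 6 4-oxo-5β-methyl-Δ9(10)-octalin carrying C8 as spiro-1,3-dithiolane
Conditions: HS(CH2)2SH, p-TsOH (cat.), AcOH, rt
Reagents that add atoms: ethane-1,2-dithiol, SCCS
Why: chemoselective dithioketalisation of the conjugated C8 carbonyl (the neopentyl C4 ketone reacts much more slowly) keeps C9=C10 in place and masks the enone for the base, Grignard and borane steps that follow.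

Step 4
Reactants: 6 C8-dithiolane ketone
Product: 7 C3=C4 enol triflate of 6
Conditions: KHMDS, THF, −78 °C; PhNTf2, −78 → 0 °C
Reagents that add atoms: N-phenylbis(trifluoromethanesulfonimide), O=S(=O)(N(c1ccccc1)S(=O)(=O)C(F)(F)F)C(F)(F)F
Why: enol triflate formation: the C4 ketone can enolise only toward C3 because C5 is quaternary, and the potassium enolate is O-sulfonylated.

Step 5
Reactants: 7 enol triflate
Product: 8 4,5β-dimethyl-Δ3,Δ9(10)-octalin C8-dithiolane
Conditions: MeMgBr, Fe(acac)3 (5 mol %), THF/NMP, −30 → 0 °C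
Reagents that add atoms: methylmagnesium bromide, C[Mg]Br
Why: iron-catalysed Kumada-type cross-coupling of the alkenyl triflate installs the C4 methyl (C14) under conditions expected to tolerate the dithiolane.

Step 6
Reactants: 8 diene dithiolane
Product: 10 3α-hydroxy-4β,5β-dimethyl-Δ9(10)-octalin C8-dithiolane, via C3-alkylborane 9 (not isolated)
Conditions: BH3·SMe2 (1.1 equiv), THF, 0 °C → rt; then NaBO3·4H2O, THF/H2O, rt
Reagents that add atoms: borane–dimethyl sulfide, C[S+](C)[BH3-]; sodium perborate, [Na+].[Na+].O[B-]1(O)OO[B-](O)(O)OO1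
Why: hydroboration–oxidation: borane adds syn and anti-Markovnikov to C3=C4 from the α face, opposite the pseudo-axial C5 methyl, so H enters at C4α (methyl ends β, cis to the C5 methyl) and boron at C3α, and oxidation with retention gives the 3α-alcohol; the C9=C10 alkene, flanked by the dithiolane carbon and quaternary C5, should react much more slowly.

Step 7
Reactants: 10 hydroxy dithiolane
Product: 11 3α-hydroxy-4β,5β-dimethyl-Δ9(10)-octal-8-one
Conditions: MeI (excess), CaCO3, MeCN/H2O (4:1), 45 °C
Reagents that add atoms: water, O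
Why: alkylative hydrolysis of the dithiolane (S-methylation, ionisation to the allylic thionium ion, capture by water) restores the conjugated enone under buffered conditions that spare the alcohol and the stereocentres.

Step 8
Reactants: 11 hydroxy enone
Product: 12 3α-(triethylsilyloxy)-4β,5β-dimethyl-Δ9(10)-octal-8-one
Conditions: TESCl, imidazole, CH2Cl2, 0 °C → rt
Reagents that add atoms: chlorotriethylsilane, CC[Si](Cl)(CC)CC
Why: standard silylation; TES is chosen because the mild acid of step 13 removes it while the more robust secondary TBS ether at O9 stays.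

Step 9
Reactants: 12 TES-protected enone
Product: 13 3α-(triethylsilyloxy)-4β,5β-dimethyl-10βH-decal-8-one (cis-fused)
Conditions: H2 (1 atm), 10% Pd/C, EtOAc/pyridine, rt
Reagents that add atoms: none
Why: heterogeneous hydrogenation: as with 10-methyl-Δ1(9)-octal-2-ones and Δ4-3-keto steroids over Pd in pyridine, hydrogen should be delivered to C10 on the face of the angular methyl, giving the cis-fused decalone (10β-H).

Step 10
Reactants: 13 cis-decalone
Product: 14 8-(tert-butyldimethylsilyloxy)-Δ8(9) enol ether of 13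
Conditions: TBSOTf, Et3N, CH2Cl2, 0 °C → rt (equilibrating)
Reagents that add atoms: tert-butyldimethylsilyl trifluoromethanesulfonate, CC(C)(C)[Si](C)(C)OS(=O)(=O)C(F)(F)F
Why: silyl enol ether formation under thermodynamic control; the cis-decalone in its steroid-like conformation (C5 methyl equatorial on ring B) should enolise toward the ring-fusion side, C9, as 3-keto-5β-steroids give Δ3-enol derivatives.

Step 11
Reactants: 14 silyl enol ether
Product: 16 9β-(tert-butyldimethylsilyloxy)-3α-(triethylsilyloxy)-4β,5β-dimethyl-10βH-decal-8-one, via 8β,9β-epoxy silyl ether 15 (not isolated)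
Conditions: mCPBA (1.1 equiv), CH2Cl2, −20 °C → rt
Reagents that add atoms: 3-chloroperoxybenzoic acid, OOC(=O)c1cccc(Cl)c1
Why: Rubottom oxidation: the peracid attacks the enol ether on the convex β face (the α face is covered by the axial C5–C4 bond of ring A), and opening of the silyloxy epoxide with 1,4-silyl shift gives the α-silyloxy ketone with the equatorial 9β-oxygen, which is also the more stable epimer.

Step 12
Reactants: 16 α-silyloxy ketone; 17 1-(tert-butyldimethylsilyloxy)propan-2-one
Product: 18 C7 aldol adduct, 7-[1-(tert-butyldimethylsilyloxy)-2-hydroxypropan-2-yl] derivative of 16 (mixture at C7 and C11)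
Conditions: LDA, THF, −78 °C; ZnCl2; then 17, −78 → −40 °C; aq. NH4Cl
Reagents that add atoms: none
Why: aldol addition: LDA removes a C7 proton (C9–H is a hindered α-silyloxy methine) and the zinc enolate adds to ketone 17; the new centres C7 and C11 form as a mixture of no consequence because both become sp2 in step 13.

Step 13
Reactants: 18 aldol adduct
Product: 19 9β-(tert-butyldimethylsilyloxy)-10βH-furanoeremophilan-3α-ol (3-methylfuran fused at C7–C8, O on C8)
Conditions: CSA (0.1 equiv), MeOH/CH2Cl2 (1:1), 0 °C → rt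
Reagents that add atoms: none
Why: acid-catalysed cleavage of the TES and primary TBS ethers, 5-exo hemiketalisation of O12 onto C8 and two dehydrations (Paal–Knorr-type cyclodehydration driven by aromatisation) give the furan and free the C3 hydroxyl, while the hindered secondary TBS ether at O9 should survive.

Step 14
Reactants: 19 furanol; 20 acryloyl chloride
Product: 21 9β-(tert-butyldimethylsilyloxy)-10βH-furanoeremophilan-3α-yl acrylate
Conditions: i-Pr2NEt, DMAP (cat.), CH2Cl2, −20 → 0 °C
Reagents that add atoms: none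
Why: DMAP-catalysed O-acylation of the only free hydroxyl; no stereocentre is affected.

Step 15
Reactants: 21 furan acrylate
Product: 23 (7(11)Z)-12-hydroxy-8-oxo-9β-(tert-butyldimethylsilyloxy)-10βH-eremophil-7(11)-en-3α-yl acrylate, via (Z)-keto-enal 22 (not isolated)
Conditions: DMDO (1.1 equiv), acetone, −78 → −20 °C; evaporate; NaBH4, CH2Cl2/EtOH, −78 °C; pH 7 buffer
Reagents that add atoms: dimethyldioxirane, CC1(C)OO1
Why: oxidative furan ring opening: DMDO epoxidises the electron-rich furan (the acrylate is electron-poor and inert) and the epoxide opens to the cis-enedione, whose Z geometry (C12 aldehyde cis to the C8 ketone) is dictated by the former ring; NaBH4 at −78 °C then reduces the aldehyde 1,2 in preference to the hindered conjugated ketone and the acrylate.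

Step 16
Reactants: 23 hydroxy-enone acrylate; 4 (1E,3E)-1-iodo-2-methylnona-1,3-diene
Product: 24 9-O-TBS ether of the target
Conditions: Pd(OAc)2 (10 mol %), Bu4NCl, NaHCO3, DMF, rt → 40 °C, dark
Reagents that add atoms: none
Why: Mizoroki–Heck reaction under phase-transfer (tetraalkylammonium chloride) conditions: Pd(0) formed in situ inserts into the C–I bond of 4 with retention of the 1E geometry, the dienyl–Pd(II) species adds syn across C2′=C3′ with the dienyl group going to the unsubstituted electrophilic β-carbon C3′ (forming C3′–C4′), and syn β-hydride elimination from the rotamer with the ester anti to the dienyl group releases the 2′E alkene while bicarbonate regenerates Pd(0). The closest known reaction type is the ligand-free vinylation of acrylates with (E)-alkenyl iodides to (2E,4E)-dienoates. No ring is closed and no stereocentre is formed; the only new stereo-element is the 2′E double bond, set by the syn-insertion/syn-elimination sequence, while 4′E and 6′E are carried over from 4. The step needs chemoselectivity for the monosubstituted acrylate over the tetrasubstituted C7=C11 enone, which is too hindered for migratory insertion, and tolerance of the free C12 hydroxyl and the 9-silyloxy ketone, which the near-neutral, low-temperature conditions should secure.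

Step 17
Reactants: 24 9-O-TBS ether of the target
Product: 25 target, (3R,4R,5R,9R,10S)-9,12-dihydroxy-8-oxoeremophil-7(11)Z-en-3-yl (2E,4E,6E)-5-methyldodeca-2,4,6-trienoate
Conditions: TBAF/AcOH (1:1), THF, 0 °C → rt
Reagents that add atoms: none
Why: fluoride-mediated desilylation buffered with acetic acid removes the remaining TBS ether without touching the trienoate, the α-ketol or the acid-sensitive (Z)-γ-hydroxy enone.

Compound list
1 | (E)-oct-2-enal | CCCCC/C=C/C=O | starting material
2 | (E)-non-3-en-1-yne | CCCCC/C=C/C#C | intermediate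
3 | [(1E,3E)-2-methylnona-1,3-dien-1-yl]dimethylalane | CCCCC/C=C/C(C)=C/[Al](C)C | intermediate
4 | (1E,3E)-1-iodo-2-methylnona-1,3-diene | CCCCC/C=C/C(C)=C/I | intermediate
5 | (S)-Wieland–Miescher ketone, (S)-8a-methyl-3,4,8,8a-tetrahydronaphthalene-1,6(2H,7H)-dione | C[C@]12CCC(=O)C=C1CCCC2=O | starting material
6 | 4-oxo-5β-methyl-Δ9(10)-octalin with C8 as spiro-1,3-dithiolane | O=C1CCCC2=CC3(SCCS3)CC[C@]12C | intermediate
7 | C3=C4 enol triflate of 6 | O=S(=O)(OC1=CCCC2=CC3(SCCS3)CC[C@]12C)C(F)(F)F | intermediate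
8 | 4,5β-dimethyl-Δ3,Δ9(10)-octalin with C8 as spiro-1,3-dithiolane | CC1=CCCC2=CC3(SCCS3)CC[C@]12C | intermediate
9 | 3α-boryl-4β,5β-dimethyl-Δ9(10)-octalin C8-dithiolane | B[C@@H]1CCC2=CC3(SCCS3)CC[C@]2(C)[C@H]1C | intermediate
10 | 3α-hydroxy-4β,5β-dimethyl-Δ9(10)-octalin C8-dithiolane | O[C@@H]1CCC2=CC3(SCCS3)CC[C@]2(C)[C@H]1C | intermediate
11 | 3α-hydroxy-4β,5β-dimethyl-Δ9(10)-octal-8-one, (4aR,5R,6R)-6-hydroxy-4a,5-dimethyl-4,4a,5,6,7,8-hexahydronaphthalen-2(3H)-one | O[C@@H]1CCC2=CC(=O)CC[C@]2(C)[C@H]1C | intermediate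
12 | 3α-(triethylsilyloxy)-4β,5β-dimethyl-Δ9(10)-octal-8-one | CC[Si](CC)(CC)O[C@@H]1CCC2=CC(=O)CC[C@]2(C)[C@H]1C | intermediate
13 | 3α-(triethylsilyloxy)-4β,5β-dimethyl-10βH-decal-8-one (cis-fused) | CC[Si](CC)(CC)O[C@@H]1CC[C@@H]2CC(=O)CC[C@]2(C)[C@H]1C | intermediate
14 | 8-(tert-butyldimethylsilyloxy)-Δ8(9) enol ether of 13 | CC[Si](CC)(CC)O[C@@H]1CC[C@@H]2C=C(O[Si](C)(C)C(C)(C)C)CC[C@]2(C)[C@H]1C | intermediate
15 | 8β,9β-epoxide of 14 | CC[Si](CC)(CC)O[C@@H]1CC[C@@H]2[C@H]3O[C@@]3(O[Si](C)(C)C(C)(C)C)CC[C@]2(C)[C@H]1C | intermediate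
16 | 9β-(tert-butyldimethylsilyloxy)-3α-(triethylsilyloxy)-4β,5β-dimethyl-10βH-decal-8-one | CC[Si](CC)(CC)O[C@@H]1CC[C@@H]2[C@@H](O[Si](C)(C)C(C)(C)C)C(=O)CC[C@]2(C)[C@H]1C | intermediate
17 | 1-(tert-butyldimethylsilyloxy)propan-2-one | CC(=O)CO[Si](C)(C)C(C)(C)C | starting material
18 | C7 aldol adduct of 16 with 17 (mixture at C7 and C11) | CC[Si](CC)(CC)O[C@@H]1CC[C@@H]2[C@@H](O[Si](C)(C)C(C)(C)C)C(=O)C(C(C)(O)CO[Si](C)(C)C(C)(C)C)C[C@]2(C)[C@H]1C | intermediate
19 | 9β-(tert-butyldimethylsilyloxy)-10βH-furanoeremophilan-3α-ol | O[C@@H]1CC[C@@H]2[C@@H](O[Si](C)(C)C(C)(C)C)c3occ(C)c3C[C@]2(C)[C@H]1C | intermediate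
20 | acryloyl chloride | C=CC(=O)Cl | starting material
21 | 9β-(tert-butyldimethylsilyloxy)-10βH-furanoeremophilan-3α-yl acrylate | C=CC(=O)O[C@@H]1CC[C@@H]2[C@@H](O[Si](C)(C)C(C)(C)C)c3occ(C)c3C[C@]2(C)[C@H]1C | intermediate
22 | (7(11)Z)-8,12-dioxo-9β-(tert-butyldimethylsilyloxy)-10βH-eremophil-7(11)-en-3α-yl acrylate | C=CC(=O)O[C@@H]1CC[C@@H]2[C@@H](O[Si](C)(C)C(C)(C)C)C(=O)/C(=C(/C)C=O)C[C@]2(C)[C@H]1C | intermediate
23 | (7(11)Z)-12-hydroxy-8-oxo-9β-(tert-butyldimethylsilyloxy)-10βH-eremophil-7(11)-en-3α-yl acrylate | C=CC(=O)O[C@@H]1CC[C@@H]2[C@@H](O[Si](C)(C)C(C)(C)C)C(=O)/C(=C(/C)CO)C[C@]2(C)[C@H]1C | intermediate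
24 | 9-O-(tert-butyldimethylsilyl) ether of the target | CCCCC/C=C/C(C)=C/C=C/C(=O)O[C@@H]1CC[C@@H]2[C@@H](O[Si](C)(C)C(C)(C)C)C(=O)/C(=C(/C)CO)C[C@]2(C)[C@H]1C | intermediate
25 | (3R,4R,5R,9R,10S)-9,12-dihydroxy-8-oxoeremophil-7(11)Z-en-3-yl (2E,4E,6E)-5-methyldodeca-2,4,6-trienoate | CCCCC/C=C/C(C)=C/C=C/C(=O)O[C@@H]1CC[C@@H]2[C@@H](O)C(=O)/C(=C(/C)CO)C[C@]2(C)[C@H]1C | target

Total step count: 17 (2 for the dienyl iodide, 15 for the core and endgame).
Longest linear sequence: 15 steps (steps 3–17, from 5 to 25).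

Steps most likely to fail

Step 6. The hydroboration may lose chemoselectivity: the C9=C10 alkene could compete, or the dithiolane sulfur could sequester borane. The fallback sets out from 8 and returns at 11. The dithiolane is first removed with MeI/CaCO3 in aqueous MeCN to give the dienone 4,5β-dimethyl-Δ3,Δ9(10)-octalin-8-one F1. Buffered mCPBA then epoxidises only the electron-rich C3=C4 alkene, from the α face opposite the C5 methyl, giving the 3α,4α-epoxy enone F2. TMSOTf/DBU (epoxide-to-allylic silyl ether isomerisation by loss of a C14 proton, then dilute acid) gives the 3α-hydroxy-4(14)-methylidene enone F3. Hydroxyl-directed hydrogenation with Crabtree's catalyst delivers hydrogen to C4 on the α face and gives 11.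

Step 13. The cyclodehydration may be accompanied by acid-promoted ionisation of the furfurylic C9–O bond, or may stall at the hemiketal stage. The fallback sets out from 18, bypasses the furan and returns at 25. Dehydration of 18 with Burgess reagent gives the protected enone, from which the 7(11)Z isomer, tris-silyl (Z)-enone F4, is separated, the E isomer being recycled by iodine/light equilibration. PPTS in MeOH at 0 °C removes only the TES ether to give 3α-alcohol F5, and acryloyl chloride/i-Pr2NEt gives bis-TBS acrylate F6. The Heck coupling with 4 under the conditions of step 16 gives bis-TBS trienoate F7, and TBAF/AcOH gives 25.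

Step 16. The coupling may suffer from slow insertion of the hindered dienyl–palladium species, partial E/Z scrambling, or dehydration of the (Z)-γ-hydroxy enone back to the furan. The fallback is a Stille coupling that sets out from 19 and 4 and returns at 24. Compound 19 is esterified with (E)-3-iodoacrylic acid (DCC, DMAP) to give furan (E)-3-iodoacrylate F8. DMDO then NaBH4, as in step 15, give hydroxy-enone (E)-3-iodoacrylate F9. Iodide 4 is converted by iodine–lithium exchange (t-BuLi, Et2O, −78 °C) and Bu3SnCl into dienylstannane F10. Coupling of F9 and F10 with Pd2(dba)3, AsPh3 and CuI in NMP at rt gives 24 with retention of both alkene geometries.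

Further compounds
F1 | step 6 | 4,5β-dimethyl-Δ3,Δ9(10)-octalin-8-one | CC1=CCCC2=CC(=O)CC[C@]12C
F2 | step 6 | 3α,4α-epoxy-4β,5β-dimethyl-Δ9(10)-octal-8-one | O1[C@@H]2CCC3=CC(=O)CC[C@]3(C)[C@]12C
F3 | step 6 | 3α-hydroxy-5β-methyl-4-methylidene-Δ9(10)-octal-8-one | O[C@@H]1CCC2=CC(=O)CC[C@]2(C)C1=C
F4 | step 13 | (7(11)Z)-9β,12-bis(tert-butyldimethylsilyloxy)-3α-(triethylsilyloxy)-10βH-eremophil-7(11)-en-8-one | CC[Si](CC)(CC)O[C@@H]1CC[C@@H]2[C@@H](O[Si](C)(C)C(C)(C)C)C(=O)/C(=C(/C)CO[Si](C)(C)C(C)(C)C)C[C@]2(C)[C@H]1C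
F5 | step 13 | (7(11)Z)-9β,12-bis(tert-butyldimethylsilyloxy)-3α-hydroxy-10βH-eremophil-7(11)-en-8-one | O[C@@H]1CC[C@@H]2[C@@H](O[Si](C)(C)C(C)(C)C)C(=O)/C(=C(/C)CO[Si](C)(C)C(C)(C)C)C[C@]2(C)[C@H]1C
F6 | step 13 | (7(11)Z)-9β,12-bis(tert-butyldimethylsilyloxy)-8-oxo-10βH-eremophil-7(11)-en-3α-yl acrylate | C=CC(=O)O[C@@H]1CC[C@@H]2[C@@H](O[Si](C)(C)C(C)(C)C)C(=O)/C(=C(/C)CO[Si](C)(C)C(C)(C)C)C[C@]2(C)[C@H]1C
F7 | step 13 | 9,12-bis-O-(tert-butyldimethylsilyl) ether of the target | CCCCC/C=C/C(C)=C/C=C/C(=O)O[C@@H]1CC[C@@H]2[C@@H](O[Si](C)(C)C(C)(C)C)C(=O)/C(=C(/C)CO[Si](C)(C)C(C)(C)C)C[C@]2(C)[C@H]1C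
F8 | step 16 | 9β-(tert-butyldimethylsilyloxy)-10βH-furanoeremophilan-3α-yl (E)-3-iodoacrylate | I/C=C/C(=O)O[C@@H]1CC[C@@H]2[C@@H](O[Si](C)(C)C(C)(C)C)c3occ(C)c3C[C@]2(C)[C@H]1C
F9 | step 16 | (7(11)Z)-12-hydroxy-8-oxo-9β-(tert-butyldimethylsilyloxy)-10βH-eremophil-7(11)-en-3α-yl (E)-3-iodoacrylate | I/C=C/C(=O)O[C@@H]1CC[C@@H]2[C@@H](O[Si](C)(C)C(C)(C)C)C(=O)/C(=C(/C)CO)C[C@]2(C)[C@H]1C
F10 | step 16 | tributyl[(1E,3E)-2-methylnona-1,3-dien-1-yl]stannane | CCCCC/C=C/C(C)=C/[Sn](CCCC)(CCCC)CCCC
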